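**Retrosynthetic overview**
1. Target ⇐ one hydride step that reduces an aldehyde, a cinnamate ester and an aryl pivalate in a trans‑3‑formyl‑2‑aryl‑2,3‑dihydrobenzofuran.
2. Dihydrofuran ⇐ C2–C3 bond by intramolecular C–H insertion of an α‑imino rhodium carbene into the ArO–CH2–Ar' ether; the carbene comes from a 1‑mesyl‑1,2,3‑triazole closed in the same flask from a terminal alkyne and MeSO2N3.
3. Alkyne ⇐ aldehyde (one‑carbon homologation); benzyl aryl ether ⇐ Mitsunobu union of methyl 5‑formylferulate (Heck product of 5‑bromo‑o‑vanillin) with O‑pivaloyl syringyl alcohol (from syringaldehyde).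
4. Ring order: both benzene rings are bought; in the key operation the triazole ring closes first and the dihydrofuran ring second, the triazole being spent as N2 as the furan ring forms.

Abbreviations: NTTL = N‑(1,8‑naphthaloyl)‑tert‑leucinate; PTTL = N‑phthaloyl‑tert‑leucinate; CuTC = Cu(O2C‑C4H3S), copper thiophene‑2‑carboxylate (monovalent copper); DIAD = diisopropyl azodicarboxylate.

Assumption: the route is written for the enantiomer of Rh2(NTTL)4 that gives the (2S) sense at the new C–O stereocentre; the first run shows which one that is.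

**Route**

Step 1
Reactants: 1 syringaldehyde (4‑hydroxy‑3,5‑dimethoxybenzaldehyde)
Product: 2 4‑formyl‑2,6‑dimethoxyphenyl 2,2‑dimethylpropanoate
Conditions: t‑BuCOCl (1.2 equiv), Et3N (1.5 equiv), DMAP (5 mol %), CH2Cl2, 0 °C to rt
Reagents that add atoms: pivaloyl chloride, CC(C)(C)C(=O)Cl
Why: DMAP‑catalysed O‑acylation (nucleophilic acyl substitution) masks the phenol against the rhodium carbene as a hindered pivalate that the final hydride step removes.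

Step 2
Reactants: 2 4‑formyl‑2,6‑dimethoxyphenyl 2,2‑dimethylpropanoate
Product: 3 4‑(hydroxymethyl)‑2,6‑dimethoxyphenyl 2,2‑dimethylpropanoate
Conditions: NaBH4 (0.6 equiv), THF/MeOH 4:1, 0 °C, 30 min
Reagents that add atoms: none
Why: Borohydride reduction of the aldehyde; the doubly ortho‑substituted aryl pivalate is inert at 0 °C.

Step 3
Reactants: 4 5‑bromo‑2‑hydroxy‑3‑methoxybenzaldehyde; 5 methyl acrylate
Product: 6 methyl (2E)‑3‑(3‑formyl‑4‑hydroxy‑5‑methoxyphenyl)prop‑2‑enoate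
Conditions: Pd(OAc)2 (3 mol %), P(o‑tol)3 (6 mol %), Et3N (3 equiv), DMF, 100 °C
Reagents that add atoms: none
Why: Mizoroki–Heck reaction; syn insertion and syn β‑hydride elimination give only the E‑cinnamate, and bromophenols bearing an aldehyde are tolerated.

Step 4
Reactants: 3 4‑(hydroxymethyl)‑2,6‑dimethoxyphenyl 2,2‑dimethylpropanoate; 6 methyl (2E)‑3‑(3‑formyl‑4‑hydroxy‑5‑methoxyphenyl)prop‑2‑enoate
Product: 7 methyl (2E)‑3‑[4‑({4‑[(2,2‑dimethylpropanoyl)oxy]‑3,5‑dimethoxyphenyl}methoxy)‑3‑formyl‑5‑methoxyphenyl]prop‑2‑enoate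
Conditions: PPh3 (1.3 equiv), DIAD (1.3 equiv), THF, 0 °C to rt
Reagents that add atoms: none
Why: Mitsunobu etherification; the acidic salicylaldehyde‑type phenol (pKa about 8) displaces the activated primary benzylic alcohol, and no stereocentre is involved.

Step 5
Reactants: 7 methyl (2E)‑3‑[4‑({4‑[(2,2‑dimethylpropanoyl)oxy]‑3,5‑dimethoxyphenyl}methoxy)‑3‑formyl‑5‑methoxyphenyl]prop‑2‑enoate
Product: 8 methyl (2E)‑3‑[4‑({4‑[(2,2‑dimethylpropanoyl)oxy]‑3,5‑dimethoxyphenyl}methoxy)‑3‑ethynyl‑5‑methoxyphenyl]prop‑2‑enoate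
Conditions: dimethyl (1‑diazo‑2‑oxopropyl)phosphonate (1.3 equiv), K2CO3 (2 equiv), MeOH/THF, 0 °C to rt, 4 h
Reagents that add atoms: Ohira–Bestmann reagent, CC(=O)C(=[N+]=[N-])P(=O)(OC)OC
Why: Seyferth–Gilbert homologation in the Ohira–Bestmann form (addition of the diazomethylphosphonate anion, loss of phosphate and N2, 1,2‑H shift of the alkylidene carbene) turns ArCHO into ArC≡CH; the methyl ester and the hindered pivalate should survive K2CO3/MeOH at this temperature.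

Step 6
Reactants: 8 methyl (2E)‑3‑[4‑({4‑[(2,2‑dimethylpropanoyl)oxy]‑3,5‑dimethoxyphenyl}methoxy)‑3‑ethynyl‑5‑methoxyphenyl]prop‑2‑enoate
Product: 12 methyl (2E)‑3‑[(2S,3S)‑2‑{4‑[(2,2‑dimethylpropanoyl)oxy]‑3,5‑dimethoxyphenyl}‑3‑formyl‑7‑methoxy‑2,3‑dihydro‑1‑benzofuran‑5‑yl]prop‑2‑enoate, via 1‑mesyl‑1,2,3‑triazole 9 (not isolated), via cis N‑mesyl aldimine 10 (not isolated), via cis aldehyde 11 (not isolated)
Conditions: MeSO2N3 (1.05 equiv), CuTC (10 mol %), CHCl3 (0.05 M), rt, 3 h; then Rh2(NTTL)4 (2 mol %, using the enantiomer that gives (2S,3S)‑10), 4 Å MS, 60 °C, 2 h; then K2CO3 (0.5 equiv), THF/H2O, rt, 1 h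
Reagents that add atoms: water, O; methanesulfonyl azide, CS(=O)(=O)N=[N+]=[N-] (its atoms sit only in 9 and 10 and are gone in 12)
Why: Proposed new method: copper‑catalysed sulfonyl azide–alkyne cycloaddition closes the triazole ring, whose open α‑diazo imine tautomer is decomposed by the chiral dirhodium tetracarboxylate to an electrophilic α‑imino carbene that inserts into the only geometrically accessible C–H bond (the ether CH2, activated by oxygen and the electron‑rich aryl, 1,5 relation, five‑membered transition state), so the ligand sphere sets C2 (cis product expected), after which the sulfonyl imine is hydrolysed and the epimerisable C3 aldehyde relaxes under mild base to the more stable trans isomer without touching C2; the closest known reaction types are Fokin–Davies enantioselective C–H insertion of triazole‑derived rhodium azavinyl carbenes run one‑pot from alkynes and Hashimoto‑type aryldiazoacetate insertion giving cis‑2‑aryl‑2,3‑dihydrobenzofurans.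

Step 7
Reactants: 12 methyl (2E)‑3‑[(2S,3S)‑2‑{4‑[(2,2‑dimethylpropanoyl)oxy]‑3,5‑dimethoxyphenyl}‑3‑formyl‑7‑methoxy‑2,3‑dihydro‑1‑benzofuran‑5‑yl]prop‑2‑enoate
Product: 13 4‑[(2S,3R)‑3‑(hydroxymethyl)‑5‑[(1E)‑3‑hydroxyprop‑1‑en‑1‑yl]‑7‑methoxy‑2,3‑dihydro‑1‑benzofuran‑2‑yl]‑2,6‑dimethoxyphenol
Conditions: i‑Bu2AlH (8 equiv), CH2Cl2, −78 to 0 °C; aq. KNaC4H4O6 work‑up
Reagents that add atoms: none
Why: Hydride reduction with i‑Bu2AlH takes the aldehyde to the primary alcohol, the cinnamate to the E‑allylic alcohol by clean 1,2‑reduction and the aryl pivalate to the free phenol; neither stereocentre is touched, and C3 stops being epimerisable once the aldehyde is reduced (the descriptor changes from 3S to 3R only through CIP priorities).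

**Compound list**
1 | syringaldehyde (4‑hydroxy‑3,5‑dimethoxybenzaldehyde) | COc1cc(C=O)cc(OC)c1O | starting material
2 | 4‑formyl‑2,6‑dimethoxyphenyl 2,2‑dimethylpropanoate | COc1cc(C=O)cc(OC)c1OC(=O)C(C)(C)C | intermediate
3 | 4‑(hydroxymethyl)‑2,6‑dimethoxyphenyl 2,2‑dimethylpropanoate | COc1cc(CO)cc(OC)c1OC(=O)C(C)(C)C | intermediate
4 | 5‑bromo‑2‑hydroxy‑3‑methoxybenzaldehyde (5‑bromo‑o‑vanillin) | COc1cc(Br)cc(C=O)c1O | starting material
5 | methyl acrylate | C=CC(=O)OC | starting material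
6 | methyl (2E)‑3‑(3‑formyl‑4‑hydroxy‑5‑methoxyphenyl)prop‑2‑enoate | COC(=O)/C=C/c1cc(OC)c(O)c(C=O)c1 | intermediate
7 | methyl (2E)‑3‑[4‑({4‑[(2,2‑dimethylpropanoyl)oxy]‑3,5‑dimethoxyphenyl}methoxy)‑3‑formyl‑5‑methoxyphenyl]prop‑2‑enoate | COC(=O)/C=C/c1cc(OC)c(OCc2cc(OC)c(OC(=O)C(C)(C)C)c(OC)c2)c(C=O)c1 | intermediate
8 | methyl (2E)‑3‑[4‑({4‑[(2,2‑dimethylpropanoyl)oxy]‑3,5‑dimethoxyphenyl}methoxy)‑3‑ethynyl‑5‑methoxyphenyl]prop‑2‑enoate | COC(=O)/C=C/c1cc(OC)c(OCc2cc(OC)c(OC(=O)C(C)(C)C)c(OC)c2)c(C#C)c1 | intermediate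
9 | methyl (2E)‑3‑{4‑({4‑[(2,2‑dimethylpropanoyl)oxy]‑3,5‑dimethoxyphenyl}methoxy)‑3‑methoxy‑5‑[1‑(methanesulfonyl)‑1H‑1,2,3‑triazol‑4‑yl]phenyl}prop‑2‑enoate | COC(=O)/C=C/c1cc(OC)c(OCc2cc(OC)c(OC(=O)C(C)(C)C)c(OC)c2)c(-c2cn(S(C)(=O)=O)nn2)c1 | intermediate (not isolated)
10 | methyl (2E)‑3‑[(2S,3S)‑2‑{4‑[(2,2‑dimethylpropanoyl)oxy]‑3,5‑dimethoxyphenyl}‑3‑{(E)‑[(methanesulfonyl)imino]methyl}‑7‑methoxy‑2,3‑dihydro‑1‑benzofuran‑5‑yl]prop‑2‑enoate (2,3‑cis) | COc1cc([C@H]2Oc3c(OC)cc(/C=C/C(=O)OC)cc3[C@H]2/C=N/S(C)(=O)=O)cc(OC)c1OC(=O)C(C)(C)C | intermediate (not isolated)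
11 | methyl (2E)‑3‑[(2S,3R)‑2‑{4‑[(2,2‑dimethylpropanoyl)oxy]‑3,5‑dimethoxyphenyl}‑3‑formyl‑7‑methoxy‑2,3‑dihydro‑1‑benzofuran‑5‑yl]prop‑2‑enoate (2,3‑cis) | COc1cc([C@H]2Oc3c(OC)cc(/C=C/C(=O)OC)cc3[C@H]2C=O)cc(OC)c1OC(=O)C(C)(C)C | intermediate (not isolated)
12 | methyl (2E)‑3‑[(2S,3S)‑2‑{4‑[(2,2‑dimethylpropanoyl)oxy]‑3,5‑dimethoxyphenyl}‑3‑formyl‑7‑methoxy‑2,3‑dihydro‑1‑benzofuran‑5‑yl]prop‑2‑enoate (2,3‑trans) | COc1cc([C@H]2Oc3c(OC)cc(/C=C/C(=O)OC)cc3[C@@H]2C=O)cc(OC)c1OC(=O)C(C)(C)C | intermediate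
13 | 4‑[(2S,3R)‑3‑(hydroxymethyl)‑5‑[(1E)‑3‑hydroxyprop‑1‑en‑1‑yl]‑7‑methoxy‑2,3‑dihydro‑1‑benzofuran‑2‑yl]‑2,6‑dimethoxyphenol | COc1cc([C@H]2Oc3c(OC)cc(/C=C/CO)cc3[C@@H]2CO)cc(OC)c1O | target

**Totals**
Total step count: 7. Longest linear sequence: 6 (steps 1, 2, 4, 5, 6, 7 from syringaldehyde).

**Steps most likely to fail, with fallbacks**

Step 6 (one‑pot triazole formation, C–H insertion, hydrolysis and epimerisation). The risks are a stepwise hydride shift with closure at nitrogen, tautomerisation of the sulfonyl imine to an enamide that aromatises to the benzofuran, and modest enantioselectivity. The fallback changes the carbene class to a donor/acceptor diazo ester, for which this ring closure is established. It sets out from 8 and comes back at 13. Rhodium‑vinylidene oxygenative addition of methanol to the alkyne ([Rh(cod)Cl]2, P(4‑FC6H4)3, 4‑picoline N‑oxide, MeOH/MeCN, 60 °C) gives methyl (2E)‑3‑[4‑({4‑[(2,2‑dimethylpropanoyl)oxy]‑3,5‑dimethoxyphenyl}methoxy)‑3‑methoxy‑5‑(2‑methoxy‑2‑oxoethyl)phenyl]prop‑2‑enoate F1. Diazo transfer (4‑acetamidobenzenesulfonyl azide, DBU, MeCN) gives methyl (2E)‑3‑[3‑(1‑diazo‑2‑methoxy‑2‑oxoethyl)‑4‑({4‑[(2,2‑dimethylpropanoyl)oxy]‑3,5‑dimethoxyphenyl}methoxy)‑5‑methoxyphenyl]prop‑2‑enoate F2. Insertion with Rh2(PTTL)4 in toluene at −60 °C (the tert‑leucinate antipode that gives 2S is used) gives methyl (2S,3R)‑2‑{4‑[(2,2‑dimethylpropanoyl)oxy]‑3,5‑dimethoxyphenyl}‑7‑methoxy‑5‑[(1E)‑3‑methoxy‑3‑oxoprop‑1‑en‑1‑yl]‑2,3‑dihydro‑1‑benzofuran‑3‑carboxylate F3, the cis ester. DBU in toluene at 60 °C epimerises C3 to methyl (2S,3S)‑2‑{4‑[(2,2‑dimethylpropanoyl)oxy]‑3,5‑dimethoxyphenyl}‑7‑methoxy‑5‑[(1E)‑3‑methoxy‑3‑oxoprop‑1‑en‑1‑yl]‑2,3‑dihydro‑1‑benzofuran‑3‑carboxylate F4, the trans ester. i‑Bu2AlH then reduces both esters and cleaves the pivalate to give 13.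

Step 5 (Ohira–Bestmann homologation in the presence of the aryl pivalate). The risk is methanolysis of the pivalate; the freed phenoxide would expel the salicylaldehyde‑type phenoxide through a quinone methide. The fallback changes the order of events so that the pivalate never meets methoxide. It sets out from 6 and comes back at 8. The same homologation on the free phenol gives methyl (2E)‑3‑(3‑ethynyl‑4‑hydroxy‑5‑methoxyphenyl)prop‑2‑enoate F5, which is joined to 3 under the Mitsunobu conditions of step 4 to give 8 directly.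

Step 4 (Mitsunobu on a doubly ortho‑substituted, hydrogen‑bonded phenol with an electron‑rich benzylic alcohol). The risks are slow coupling and self‑condensation of the benzylic alcohol. The fallback replaces the redox condensation by a Williamson alkylation. It sets out from 3 and comes back at 7. Appel bromination (CBr4, PPh3, CH2Cl2, 0 °C) gives 4‑(bromomethyl)‑2,6‑dimethoxyphenyl 2,2‑dimethylpropanoate F6, which alkylates phenol 6 (K2CO3, acetone, 50 °C) to give 7.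

**Further compounds**
F1 | step 6 | methyl (2E)‑3‑[4‑({4‑[(2,2‑dimethylpropanoyl)oxy]‑3,5‑dimethoxyphenyl}methoxy)‑3‑methoxy‑5‑(2‑methoxy‑2‑oxoethyl)phenyl]prop‑2‑enoate | COC(=O)/C=C/c1cc(OC)c(OCc2cc(OC)c(OC(=O)C(C)(C)C)c(OC)c2)c(CC(=O)OC)c1
F2 | step 6 | methyl (2E)‑3‑[3‑(1‑diazo‑2‑methoxy‑2‑oxoethyl)‑4‑({4‑[(2,2‑dimethylpropanoyl)oxy]‑3,5‑dimethoxyphenyl}methoxy)‑5‑methoxyphenyl]prop‑2‑enoate | COC(=O)/C=C/c1cc(OC)c(OCc2cc(OC)c(OC(=O)C(C)(C)C)c(OC)c2)c(C(=[N+]=[N-])C(=O)OC)c1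
F3 | step 6 | methyl (2S,3R)‑2‑{4‑[(2,2‑dimethylpropanoyl)oxy]‑3,5‑dimethoxyphenyl}‑7‑methoxy‑5‑[(1E)‑3‑methoxy‑3‑oxoprop‑1‑en‑1‑yl]‑2,3‑dihydro‑1‑benzofuran‑3‑carboxylate (2,3‑cis) | COc1cc([C@H]2Oc3c(OC)cc(/C=C/C(=O)OC)cc3[C@H]2C(=O)OC)cc(OC)c1OC(=O)C(C)(C)C
F4 | step 6 | methyl (2S,3S)‑2‑{4‑[(2,2‑dimethylpropanoyl)oxy]‑3,5‑dimethoxyphenyl}‑7‑methoxy‑5‑[(1E)‑3‑methoxy‑3‑oxoprop‑1‑en‑1‑yl]‑2,3‑dihydro‑1‑benzofuran‑3‑carboxylate (2,3‑trans) | COc1cc([C@H]2Oc3c(OC)cc(/C=C/C(=O)OC)cc3[C@@H]2C(=O)OC)cc(OC)c1OC(=O)C(C)(C)C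
F5 | step 5 | methyl (2E)‑3‑(3‑ethynyl‑4‑hydroxy‑5‑methoxyphenyl)prop‑2‑enoate | COC(=O)/C=C/c1cc(OC)c(O)c(C#C)c1
F6 | step 4 | 4‑(bromomethyl)‑2,6‑dimethoxyphenyl 2,2‑dimethylpropanoate | COc1cc(CBr)cc(OC)c1OC(=O)C(C)(C)C
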